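**Strategy**

The pyran ring is cut at both of its bonds to the benzene ring, C4–C4a and O1–C8a, which turns the chromene into an aryne (C4a≡C8a) plus 3-methylbut-2-enal. In one operation the aryne inserts into the aldehyde C=O bond, making the aryl–carbon and aryl–oxygen bonds; the benzoxete then opens to an ortho-quinone methide and an oxa-6π electrocyclisation closes the pyran ring. The step exploits the oxygen at C5, next to C4a: as its MOM ether it polarises the aryne so that the aldehyde oxygen ends up at C8a. The precursor is an ortho-(trimethylsilyl)aryl triflate that already carries the prenyl group, the bibenzyl chain and both MOM ethers.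

Key step: step 9

Remark: the target is achiral (no stereocentre, no stereogenic double bond), so no stereocontrol is needed. Atom numbers in the text are those of the 2H-chromene (O1, C2, C3, C4, C4a, C5 to C8, C8a); ring A is the benzene ring of the chromene and ring B the 4-hydroxyphenyl ring. 4-Acetoxystyrene, 3-bromo-5-chlorophenol and 3-methylbut-2-enal are taken as commercial.

**Route**

Step 1
Reactants: 1 4-acetoxystyrene (4-ethenylphenyl acetate); 2 3-bromo-5-chlorophenol
Product: 5 3-chloro-5-[2-(4-hydroxyphenyl)ethyl]phenol, via alkylborane 3 (not isolated), via coupled acetate 4 (not isolated)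
Conditions: 1, 9-BBN (1.1 equiv), THF, 0 °C to rt; then 2, Pd(dppf)Cl2 (3 mol %), aq NaOH (3 M), 65 °C; then MeOH, rt; dilute HCl work-up
Reagents that add atoms: none
Why: Anti-Markovnikov hydroboration of the styrene followed by B-alkyl Suzuki–Miyaura coupling should engage only the C–Br bond of 2 (the C–Cl bond is inert to this catalyst at 65 °C), and the aqueous hydroxide cleaves the aryl acetate in the same pot.

Step 2
Reactants: 5 3-chloro-5-[2-(4-hydroxyphenyl)ethyl]phenol
Product: 6 1-chloro-3-(methoxymethoxy)-5-{2-[4-(methoxymethoxy)phenyl]ethyl}benzene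
Conditions: MOMCl (2.6 equiv), i-Pr2NEt (3.5 equiv), CH2Cl2, 0 °C to rt
Reagents that add atoms: chloromethyl methyl ether (MOMCl), COCCl
Why: O-alkylation of both phenols gives acetal ethers that tolerate hydroxide, organolithium bases and fluoride and later serve as ortho-directing groups.

Step 3
Reactants: 6 1-chloro-3-(methoxymethoxy)-5-{2-[4-(methoxymethoxy)phenyl]ethyl}benzene
Product: 7 3-(methoxymethoxy)-5-{2-[4-(methoxymethoxy)phenyl]ethyl}phenol
Conditions: Pd2(dba)3 (2 mol %), tBuXPhos (8 mol %), KOH (3 equiv), 1,4-dioxane/H2O, 100 °C; then dilute HCl to pH 6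
Reagents that add atoms: potassium hydroxide (KOH), [K+].[OH-]
Why: Palladium-catalysed hydroxylation of the aryl chloride (C–O cross-coupling with hydroxide) unmasks the one phenol that later becomes the triflate, so the two ring A oxygens are differentiated without a statistical protection, and MOM ethers are inert to hot aqueous KOH.

Step 4
Reactants: 7 3-(methoxymethoxy)-5-{2-[4-(methoxymethoxy)phenyl]ethyl}phenol
Product: 8 4-bromo-3-(methoxymethoxy)-5-{2-[4-(methoxymethoxy)phenyl]ethyl}phenol
Conditions: NBS (1.0 equiv), MeCN, −20 to 0 °C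
Reagents that add atoms: N-bromosuccinimide (NBS), O=C1CCC(=O)N1Br
Why: Electrophilic aromatic bromination of the free phenol should go mainly para to the hydroxyl group (between the OMOM group and the side chain), ring B being a far less activated monoalkoxyarene; any isomer brominated ortho to the hydroxyl would be removed by chromatography.

Step 5
Reactants: 8 4-bromo-3-(methoxymethoxy)-5-{2-[4-(methoxymethoxy)phenyl]ethyl}phenol
Product: 10 3-(methoxymethoxy)-5-{2-[4-(methoxymethoxy)phenyl]ethyl}-4-(3-methylbut-2-en-1-yl)phenol, via dilithio species 9 (not isolated)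
Conditions: n-BuLi (2.2 equiv), THF, −78 °C; then prenyl bromide (1.2 equiv), −78 to 0 °C; aq NH4Cl
Reagents that add atoms: 1-bromo-3-methylbut-2-ene (prenyl bromide), CC(C)=CCBr
Why: Deprotonation of the phenol and bromine–lithium exchange give an aryllithium chelated by the neighbouring MOM oxygen, which should be alkylated by prenyl bromide in an SN2 reaction at the primary carbon, while the lithium phenoxide is not alkylated in THF at low temperature.

Step 6
Reactants: 10 3-(methoxymethoxy)-5-{2-[4-(methoxymethoxy)phenyl]ethyl}-4-(3-methylbut-2-en-1-yl)phenol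
Product: 11 3-(methoxymethoxy)-5-{2-[4-(methoxymethoxy)phenyl]ethyl}-4-(3-methylbut-2-en-1-yl)phenyl N-(propan-2-yl)carbamate
Conditions: isopropyl isocyanate (1.5 equiv), Et3N (0.2 equiv), CH2Cl2, rt
Reagents that add atoms: isopropyl isocyanate, CC(C)N=C=O
Why: Base-catalysed addition of the phenol to the isocyanate gives an N–H carbamate, which directs ortho-metalation and can later be removed under mild basic conditions.

Step 7
Reactants: 11 3-(methoxymethoxy)-5-{2-[4-(methoxymethoxy)phenyl]ethyl}-4-(3-methylbut-2-en-1-yl)phenyl N-(propan-2-yl)carbamate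
Product: 15 3-(methoxymethoxy)-5-{2-[4-(methoxymethoxy)phenyl]ethyl}-4-(3-methylbut-2-en-1-yl)-2-(trimethylsilyl)phenyl N-(propan-2-yl)carbamate, via N-silyl carbamate 12 (not isolated), via aryllithium 13 (not isolated), via N-silyl arylsilane 14 (not isolated)
Conditions: TBSOTf (1.05 equiv), TMEDA (1.1 equiv), Et2O, 0 °C; then TMEDA (2.2 equiv), n-BuLi (2.3 equiv), −78 °C; TMSCl (3 equiv), −78 °C to rt; brief aq NaHSO4 work-up
Reagents that add atoms: chlorotrimethylsilane (TMSCl), C[Si](C)(C)Cl
Why: After in situ N-silylation, directed ortho-metalation should take place at the only ring position flanked by two directing groups (carbamate and OMOM), the aryllithium is trapped by TMSCl, and the N-silyl group is lost on work-up.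

Step 8
Reactants: 15 3-(methoxymethoxy)-5-{2-[4-(methoxymethoxy)phenyl]ethyl}-4-(3-methylbut-2-en-1-yl)-2-(trimethylsilyl)phenyl N-(propan-2-yl)carbamate
Product: 17 3-(methoxymethoxy)-5-{2-[4-(methoxymethoxy)phenyl]ethyl}-4-(3-methylbut-2-en-1-yl)-2-(trimethylsilyl)phenyl trifluoromethanesulfonate, via silylphenol 16 (not isolated)
Conditions: DBU (1.5 equiv), Et2NH (1.2 equiv), MeCN, 40 °C; then PhNTf2 (1.5 equiv), rt
Reagents that add atoms: N-phenylbis(trifluoromethanesulfonimide) (PhNTf2), O=S(=O)(N(c1ccccc1)S(=O)(=O)C(F)(F)F)C(F)(F)F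
Why: DBU-induced E1cB fragmentation of the N–H carbamate releases the phenoxide (the isocyanate is scavenged by diethylamine), which is sulfonylated in the same flask to give the ortho-silylaryl triflate.

Step 9
Reactants: 17 3-(methoxymethoxy)-5-{2-[4-(methoxymethoxy)phenyl]ethyl}-4-(3-methylbut-2-en-1-yl)-2-(trimethylsilyl)phenyl trifluoromethanesulfonate; 18 3-methylbut-2-enal
Product: 22 5-(methoxymethoxy)-7-{2-[4-(methoxymethoxy)phenyl]ethyl}-2,2-dimethyl-6-(3-methylbut-2-en-1-yl)-2H-chromene, via aryne 19 (not isolated), via benzoxete 20 (not isolated), via ortho-quinone methide 21 (not isolated)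
Conditions: CsF (3 equiv), 18 (5 equiv), MeCN, rt to 40 °C, 17 added slowly
Reagents that add atoms: none
Why: Fluoride attacks silicon in 17 and triflate leaves, giving aryne 19; the carbonyl oxygen of 18 adds to C8a, the aryne carbon remote from the inductively withdrawing OMOM group, and the resulting C4a aryl anion collapses onto the oxocarbenium carbon, so a formal [2+2] cycloaddition makes the aryl–O and aryl–C bonds of benzoxete 20. Conrotatory 4π ring opening of 20 gives ortho-quinone methide 21, whose thermally allowed disrotatory oxa-6π electrocyclisation (O1 onto the dimethyl-substituted terminus) closes the pyran ring and restores the benzene ring. The closest known reaction type is the annulation of fluoride-generated arynes with α,β-unsaturated aldehydes to 2H-chromenes. No stereocentre remains in 22 (the one in 20 is lost on ring opening) and the ring alkene is cis by ring constraint. The step needs regioselectivity (O at C8a, C at C4a), secured by the aryne polarisation and the unhindered C8a next to C8–H, and chemoselectivity for C=O insertion over ene reaction with prenyl groups, secured by the excess of 18, slow aryne generation and side chains that cannot reach the aryne intramolecularly. The β,β-disubstitution of 18 disfavours a competing [4+2] mode.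

Step 10
Reactants: 22 5-(methoxymethoxy)-7-{2-[4-(methoxymethoxy)phenyl]ethyl}-2,2-dimethyl-6-(3-methylbut-2-en-1-yl)-2H-chromene
Product: 23 7-[2-(4-hydroxyphenyl)ethyl]-2,2-dimethyl-6-(3-methylbut-2-en-1-yl)-2H-chromen-5-ol (target)
Conditions: aq HCl (3 M)/MeOH 1:10, rt to 40 °C, stopped at full conversion
Reagents that add atoms: none
Why: Acid-catalysed acetal exchange with methanol removes both MOM groups under conditions mild enough that the ortho-prenylphenol and the 2,2-dimethylchromene are expected to survive.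

**Compound list**

1 | 4-acetoxystyrene | CC(=O)Oc1ccc(C=C)cc1 | starting material
2 | 3-bromo-5-chlorophenol | Oc1cc(Br)cc(Cl)c1 | starting material
3 | 4-[2-(9-borabicyclo[3.3.1]nonan-9-yl)ethyl]phenyl acetate | CC(=O)Oc1ccc(CCB2C3CCCC2CCC3)cc1 | intermediate, not isolated
4 | 4-[2-(3-chloro-5-hydroxyphenyl)ethyl]phenyl acetate | CC(=O)Oc1ccc(CCc2cc(O)cc(Cl)c2)cc1 | intermediate, not isolated
5 | 3-chloro-5-[2-(4-hydroxyphenyl)ethyl]phenol | Oc1ccc(CCc2cc(O)cc(Cl)c2)cc1 | intermediate
6 | 1-chloro-3-(methoxymethoxy)-5-{2-[4-(methoxymethoxy)phenyl]ethyl}benzene | COCOc1ccc(CCc2cc(Cl)cc(OCOC)c2)cc1 | intermediate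
7 | 3-(methoxymethoxy)-5-{2-[4-(methoxymethoxy)phenyl]ethyl}phenol | COCOc1ccc(CCc2cc(O)cc(OCOC)c2)cc1 | intermediate
8 | 4-bromo-3-(methoxymethoxy)-5-{2-[4-(methoxymethoxy)phenyl]ethyl}phenol | Brc1c(CCc2ccc(OCOC)cc2)cc(O)cc1OCOC | intermediate
9 | lithium 4-lithio-3-(methoxymethoxy)-5-{2-[4-(methoxymethoxy)phenyl]ethyl}phenoxide | [Li]c1c(CCc2ccc(OCOC)cc2)cc(O[Li])cc1OCOC | intermediate, not isolated
10 | 3-(methoxymethoxy)-5-{2-[4-(methoxymethoxy)phenyl]ethyl}-4-(3-methylbut-2-en-1-yl)phenol | CC(C)=CCc1c(CCc2ccc(OCOC)cc2)cc(O)cc1OCOC | intermediate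
11 | 3-(methoxymethoxy)-5-{2-[4-(methoxymethoxy)phenyl]ethyl}-4-(3-methylbut-2-en-1-yl)phenyl N-(propan-2-yl)carbamate | CC(C)=CCc1c(CCc2ccc(OCOC)cc2)cc(OC(=O)NC(C)C)cc1OCOC | intermediate
12 | N-(tert-butyldimethylsilyl) derivative of carbamate 11 | CC(C)=CCc1c(CCc2ccc(OCOC)cc2)cc(OC(=O)N(C(C)C)[Si](C)(C)C(C)(C)C)cc1OCOC | intermediate, not isolated
13 | 2-lithio derivative of 12 (lithium between the carbamate and OMOM groups) | CC(C)=CCc1c(CCc2ccc(OCOC)cc2)cc(OC(=O)N(C(C)C)[Si](C)(C)C(C)(C)C)c([Li])c1OCOC | intermediate, not isolated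
14 | 2-(trimethylsilyl) derivative of 12 | CC(C)=CCc1c(CCc2ccc(OCOC)cc2)cc(OC(=O)N(C(C)C)[Si](C)(C)C(C)(C)C)c([Si](C)(C)C)c1OCOC | intermediate, not isolated
15 | 3-(methoxymethoxy)-5-{2-[4-(methoxymethoxy)phenyl]ethyl}-4-(3-methylbut-2-en-1-yl)-2-(trimethylsilyl)phenyl N-(propan-2-yl)carbamate | CC(C)=CCc1c(CCc2ccc(OCOC)cc2)cc(OC(=O)NC(C)C)c([Si](C)(C)C)c1OCOC | intermediate
16 | 3-(methoxymethoxy)-5-{2-[4-(methoxymethoxy)phenyl]ethyl}-4-(3-methylbut-2-en-1-yl)-2-(trimethylsilyl)phenol | CC(C)=CCc1c(CCc2ccc(OCOC)cc2)cc(O)c([Si](C)(C)C)c1OCOC | intermediate, not isolated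
17 | 3-(methoxymethoxy)-5-{2-[4-(methoxymethoxy)phenyl]ethyl}-4-(3-methylbut-2-en-1-yl)-2-(trimethylsilyl)phenyl trifluoromethanesulfonate | CC(C)=CCc1c(CCc2ccc(OCOC)cc2)cc(OS(=O)(=O)C(F)(F)F)c([Si](C)(C)C)c1OCOC | intermediate
18 | 3-methylbut-2-enal | CC(C)=CC=O | starting material
19 | 3-(methoxymethoxy)-5-{2-[4-(methoxymethoxy)phenyl]ethyl}-4-(3-methylbut-2-en-1-yl)-1,2-didehydrobenzene (aryne) | CC(C)=CCC1=C(OCOC)C#CC=C1CCc2ccc(OCOC)cc2 | intermediate, not isolated
20 | 3-(methoxymethoxy)-5-{2-[4-(methoxymethoxy)phenyl]ethyl}-4-(3-methylbut-2-en-1-yl)-2-(2-methylprop-1-en-1-yl)-2H-benzo[b]oxete (racemic) | CC(C)=CCc1c(CCc2ccc(OCOC)cc2)cc2OC(C=C(C)C)c2c1OCOC | intermediate, not isolated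
21 | 5-(methoxymethoxy)-3-{2-[4-(methoxymethoxy)phenyl]ethyl}-4-(3-methylbut-2-en-1-yl)-6-(3-methylbut-2-en-1-ylidene)cyclohexa-2,4-dien-1-one | CC(C)=CCC1=C(OCOC)C(=CC=C(C)C)C(=O)C=C1CCc2ccc(OCOC)cc2 | intermediate, not isolated
22 | 5-(methoxymethoxy)-7-{2-[4-(methoxymethoxy)phenyl]ethyl}-2,2-dimethyl-6-(3-methylbut-2-en-1-yl)-2H-chromene | CC(C)=CCc1c(CCc2ccc(OCOC)cc2)cc2c(c1OCOC)C=CC(C)(C)O2 | intermediate
23 | 7-[2-(4-hydroxyphenyl)ethyl]-2,2-dimethyl-6-(3-methylbut-2-en-1-yl)-2H-chromen-5-ol | CC(C)=CCc1c(CCc2ccc(O)cc2)cc2c(c1O)C=CC(C)(C)O2 | target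

**Step count and risks**

Total step count: 10. Longest linear sequence: 10 steps (from 1 and 2 to 23).

Steps most likely to fail:

1. Step 9 (key step). Capture of the aryne by the aldehyde carbonyl may lose out to ene reaction with prenyl groups or to aryne self-condensation, or the quinone methide may be trapped by a second aryne. The fallback sets out from 17 and returns to the route at 22. Aryne 19 would be generated with CsF in DMF as solvent, so that the formamide C=O bond, present in vast excess, captures it by the same insertion. The resulting 2-(dimethylamino)benzoxete F1 opens to the aminomethylene dienone F2, which is hydrolysed on aqueous work-up to salicylaldehyde F3. Addition of excess 2-methylprop-1-enylmagnesium bromide (THF, 0 °C) should give the benzylic allylic alcohol F4. Warming F4 in toluene (80 °C, optionally with catalytic pyridinium p-toluenesulfonate) should eliminate water to the same ortho-quinone methide 21, which electrocyclises to 22.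

2. Step 4. Bromination may occur ortho instead of para to the free hydroxyl, or twice. The fallback sets out from 7 and returns at 8. Silylation with triisopropylsilyl chloride and imidazole (DMF, rt) gives the triisopropylsilyl ether F5. In its NBS bromination the bulky silyl group shields both positions flanking its oxygen, so that the position para to it (ortho to OMOM) should be attacked, giving bromide F6. Bu4NF (THF, 0 °C) then removes the silyl group to give 8.

3. Step 5. The aryllithium may be quenched by proton transfer, or the phenoxide may be O-alkylated. The fallback sets out from 8 and returns at 11. Carbamoylation of 8 with isopropyl isocyanate (Et3N, CH2Cl2) gives the bromo carbamate F7. Stille coupling of F7 with tributyl(3-methylbut-2-en-1-yl)stannane (Pd(PPh3)4, DMF, 90 °C) should form the aryl–prenyl bond without any organolithium intermediate and give 11.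

**Further compounds**

F1 | step 9 | 2-(dimethylamino)-3-(methoxymethoxy)-5-{2-[4-(methoxymethoxy)phenyl]ethyl}-4-(3-methylbut-2-en-1-yl)-2H-benzo[b]oxete (racemic) | CC(C)=CCc1c(CCc2ccc(OCOC)cc2)cc2OC(N(C)C)c2c1OCOC
F2 | step 9 | 6-[(dimethylamino)methylidene]-5-(methoxymethoxy)-3-{2-[4-(methoxymethoxy)phenyl]ethyl}-4-(3-methylbut-2-en-1-yl)cyclohexa-2,4-dien-1-one | CC(C)=CCC1=C(OCOC)C(=CN(C)C)C(=O)C=C1CCc2ccc(OCOC)cc2
F3 | step 9 | 2-hydroxy-6-(methoxymethoxy)-4-{2-[4-(methoxymethoxy)phenyl]ethyl}-5-(3-methylbut-2-en-1-yl)benzaldehyde | CC(C)=CCc1c(CCc2ccc(OCOC)cc2)cc(O)c(C=O)c1OCOC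
F4 | step 9 | 2-(1-hydroxy-3-methylbut-2-en-1-yl)-3-(methoxymethoxy)-5-{2-[4-(methoxymethoxy)phenyl]ethyl}-4-(3-methylbut-2-en-1-yl)phenol (racemic) | CC(C)=CCc1c(CCc2ccc(OCOC)cc2)cc(O)c(C(O)C=C(C)C)c1OCOC
F5 | step 4 | triisopropyl[3-(methoxymethoxy)-5-{2-[4-(methoxymethoxy)phenyl]ethyl}phenoxy]silane | COCOc1ccc(CCc2cc(O[Si](C(C)C)(C(C)C)C(C)C)cc(OCOC)c2)cc1
F6 | step 4 | [4-bromo-3-(methoxymethoxy)-5-{2-[4-(methoxymethoxy)phenyl]ethyl}phenoxy]triisopropylsilane | CC(C)[Si](Oc1cc(CCc2ccc(OCOC)cc2)c(Br)c(OCOC)c1)(C(C)C)C(C)C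
F7 | step 5 | 4-bromo-3-(methoxymethoxy)-5-{2-[4-(methoxymethoxy)phenyl]ethyl}phenyl N-(propan-2-yl)carbamate | Brc1c(CCc2ccc(OCOC)cc2)cc(OC(=O)NC(C)C)cc1OCOC
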